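A direct plan would open the Sharpless epoxide of geranylgeraniol with H2O2 to the tertiary hydroperoxide A1 and alkylate its caesium salt with the aldol-derived propargylic mesylate A2; semi-hydrogenation, glycol cleavage and methylenation would give the diene A3, ring-closing metathesis the dihydrodioxin A4, and diimide reduction, desilylation and oxidation of the alcohol A5 the acid.
Its weakest steps would be:
(a) the intermolecular SN2 union of the hindered tertiary peroxide anion with the α-branched secondary propargylic sulfonate, because C3 would rest on clean inversion against elimination, allene formation and base-induced O–O cleavage;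
(b) the ring closure by RuCl2(PCy3)2(=CHPh) at high dilution, with the Pd/CaCO3–Pb(OAc)2 hydrogenation before it and the diimide reduction after it, because all three would act on an O–O bond beside three trisubstituted alkenes, on the most valuable material;
(c) the detour at the carboxyl carbon (imide, reduction, silyl ether, two-stage re-oxidation, with alkyne and sulfonate handling on the way), because about eight operations would add no bond of the skeleton.

**Plan of the new route**
The retrosynthesis cuts O2–C3 last, with the carboxyl group folded back onto C3 as a cis-β-lactone; the lactone is then cut (C3–Cα and acyl C–O) to an aldehyde and methylketene, C4–C5 by olefination, and C6–O back to the epoxide of geranylgeraniol.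
Enabling feature: O2 on C3 stands β to the carboxyl carbon, so C3, Cα, C=O and one carboxyl oxygen can form an oxetan-2-one whose C3–O bond is a strained electrophile; the hydroperoxide on C6 is tethered to C3 through C5 and C4, the distance for a 6-exo-tet attack with inversion.
Ring order: oxirane (sets C6), oxetanone (sets Cα and, through the later inversion, C3, both by catalyst), and the 1,2-dioxane only in the last step, which also frees the acid.
The weak steps do not arise: the peroxide is never alkylated intermolecularly, the ring is closed by C–O and not C=C formation without ruthenium, palladium or diimide, and the carboxyl carbon enters at its final oxidation state. One silyl group on the hydroperoxide is the only protecting group.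

Key step: step 8

Assumption: O-trimethylsilylquinidine is taken to give the (3S,4R)-cis-lactone in step 7, the sense in which quinidine-type catalysts add ketenes to aldehydes; should the sense be opposite, O-trimethylsilylquinine is used and nothing else changes.

**Route**

Step 1
Reactants: 1 (2E,6E,10E)-geranylgeraniol
Product: 2 [(2R,3R)-3-methyl-3-[(3E,7E)-4,8,12-trimethyltrideca-3,7,11-trien-1-yl]oxiran-2-yl]methanol
Conditions: Ti(OiPr)4 (10 mol %), D-(−)-diethyl tartrate (12 mol %), tBuOOH (2 equiv), 4 Å MS, CH2Cl2, −20 °C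
Reagents that add atoms: tert-butyl hydroperoxide, CC(C)(C)OO
Why: Sharpless asymmetric epoxidation is directed by the allylic hydroxyl, so only the 2,3-alkene of the four should react, and the D-tartrate ligand delivers oxygen to the face that gives the (2R,3R)-epoxide, which fixes the later C6 after one inversion.

Step 2
Reactants: 2 [(2R,3R)-3-methyl-3-[(3E,7E)-4,8,12-trimethyltrideca-3,7,11-trien-1-yl]oxiran-2-yl]methanol
Product: 3 (2R,3S,6E,10E)-3-hydroperoxy-3,7,11,15-tetramethylhexadeca-6,10,14-triene-1,2-diol
Conditions: H2O2 (anhydrous, in Et2O, 10 equiv), H3PMo12O40 (3 mol %), 0 °C to rt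
Reagents that add atoms: hydrogen peroxide, OO
Why: Molybdenum-catalysed perhydrolysis of a trisubstituted epoxide: backside attack of H2O2 at the tertiary carbon, which bears positive charge better and is remote from CH2OH, should invert it to 3S (the C6 configuration of the target), while the excess of H2O2 outcompetes the chain alkenes as nucleophile.

Step 3
Reactants: 3 (2R,3S,6E,10E)-3-hydroperoxy-3,7,11,15-tetramethylhexadeca-6,10,14-triene-1,2-diol
Product: 5 (2R,3S,6E,10E)-3,7,11,15-tetramethyl-3-[(triethylsilyl)peroxy]hexadeca-6,10,14-triene-1,2-diol, via potassium peroxide 4 (not isolated)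
Conditions: KN(SiMe3)2 (1.0 equiv), THF, −78 °C; then Et3SiCl (1.05 equiv), −78 to −40 °C
Reagents that add atoms: chlorotriethylsilane, CC[Si](Cl)(CC)CC
Why: Chemoselective O-silylation of a hydroperoxide: one equivalent of base should remove only the OOH proton, which is several pKa units more acidic than the hydroxyls, and the α-effect peroxide anion should take up the chlorosilane at low temperature while the neutral diol does not react.

Step 4
Reactants: 5 (2R,3S,6E,10E)-3,7,11,15-tetramethyl-3-[(triethylsilyl)peroxy]hexadeca-6,10,14-triene-1,2-diol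
Product: 6 (2S,5E,9E)-2,6,10,14-tetramethyl-2-[(triethylsilyl)peroxy]pentadeca-5,9,13-trienal
Conditions: NaIO4 (1.5 equiv), THF/pH 7 phosphate buffer, 0 °C to rt
Reagents that add atoms: none
Why: Malaprade glycol cleavage removes C1 as formaldehyde and leaves a non-enolisable aldehyde on the quaternary peroxy carbon, whose configuration cannot change; the silyl peroxide and the trisubstituted alkenes should be inert to periodate at neutral pH.

Step 5
Reactants: 6 (2S,5E,9E)-2,6,10,14-tetramethyl-2-[(triethylsilyl)peroxy]pentadeca-5,9,13-trienal; 7 (triphenylphosphoranylidene)acetaldehyde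
Product: 8 (2E,4S,7E,11E)-4,8,12,16-tetramethyl-4-[(triethylsilyl)peroxy]heptadeca-2,7,11,15-tetraenal
Conditions: 7 (1.5 equiv), toluene, 70 °C
Reagents that add atoms: none
Why: Wittig olefination with the formyl-stabilised ylide should give the (E)-enal and so add the two carbons that become C4 and C3; the α-oxygenated, non-enolisable aldehyde is an activated partner, the hindered product should resist a second homologation, and a stabilised ylide has no phosphorus lone pair to reduce the peroxide.

Step 6
Reactants: 8 (2E,4S,7E,11E)-4,8,12,16-tetramethyl-4-[(triethylsilyl)peroxy]heptadeca-2,7,11,15-tetraenal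
Product: 9 (4S,7E,11E)-4,8,12,16-tetramethyl-4-[(triethylsilyl)peroxy]heptadeca-7,11,15-trienal
Conditions: diethyl 2,6-dimethyl-1,4-dihydropyridine-3,5-dicarboxylate (1.2 equiv), dibenzylammonium trifluoroacetate (10 mol %), THF, rt
Reagents that add atoms: none
Why: Iminium-catalysed transfer hydrogenation: the ammonium salt turns the enal into an iminium ion that accepts hydride from the Hantzsch ester at the β-carbon, so only the conjugated C=C should be reduced, while the isolated trisubstituted alkenes, the aldehyde and the O–O bond, which the catalyst does not activate, stay untouched.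

Step 7
Reactants: 9 (4S,7E,11E)-4,8,12,16-tetramethyl-4-[(triethylsilyl)peroxy]heptadeca-7,11,15-trienal; 10 propanoyl chloride
Product: 12 (3S,4R)-3-methyl-4-[(3S,6E,10E)-3,7,11,15-tetramethyl-3-[(triethylsilyl)peroxy]hexadeca-6,10,14-trien-1-yl]oxetan-2-one, via methylketene 11 (not isolated)
Conditions: O-trimethylsilylquinidine (10 mol %), LiClO4 (2 equiv), iPr2NEt (2.5 equiv), CH2Cl2/Et2O, −78 °C; 10 (2 equiv) added over 2 h
Reagents that add atoms: none
Why: Catalytic asymmetric acyl halide–aldehyde cyclocondensation (ketene–aldehyde [2+2]): the silylated cinchona alkaloid adds to methylketene to give a Z ammonium enolate that attacks the lithium-activated aldehyde through a closed transition state and is released as the cis-β-lactone, so Cα (3S) and the carbinol carbon (4R, inverted later) are both set by the catalyst and not by the remote C6 centre; the unbranched aliphatic aldehyde is a standard substrate and the silyl peroxide should be a spectator at −78 °C.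

Step 8
Reactants: 12 (3S,4R)-3-methyl-4-[(3S,6E,10E)-3,7,11,15-tetramethyl-3-[(triethylsilyl)peroxy]hexadeca-6,10,14-trien-1-yl]oxetan-2-one
Product: 15 (2S)-2-[(3S,6S)-6-methyl-6-[(3E,7E)-4,8,12-trimethyltrideca-3,7,11-trien-1-yl]-1,2-dioxan-3-yl]propanoic acid, via caesium peroxide 13 (not isolated), via caesium carboxylate 14 (not isolated)
Conditions: CsF (1.5 equiv), DMF, 0 °C to rt; then 0.5 M aq. HCl to pH 3, 0 °C
Reagents that add atoms: none
Why: Proposed new method: fluoride cleaves the Si–O bond, and the peroxide anion so freed, tethered through C5 and C4, should attack the lactone C4 from the side opposite the ring oxygen (alkyl–oxygen fission), the strain of the oxetan-2-one and the carboxylate leaving group driving the closure. The closest known reaction types are the intramolecular 5-exo and 6-exo openings of oxetanes by hydroperoxides and the SN2 opening of cis-3,4-disubstituted β-lactones at C4 by azide, sulfonamide anions and cuprates, which proceed with inversion. The one ring formed, the 1,2-dioxane, is closed 6-exo-tet by O2–C3 bond formation; C3 is the only centre that changes, by inversion of the catalyst-set lactone C4 (4R to 3S, which turns the cis-lactone into the anti β-peroxy acid), while C6 and Cα are untouched. The selectivity needed is alkyl–oxygen over acyl–oxygen attack: attack at the carbonyl would require an eight-membered perester, whereas attack at C4 passes through a six-membered transition state, and a soft α-effect peroxide anion is the kind of nucleophile that favours C4. The carboxylate formed has no acidic α-hydrogen, so neither ring-opening by elimination nor epimerisation at Cα should follow, and acidification frees the acid.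

**Compound list**

1 | (2E,6E,10E)-geranylgeraniol | CC(C)=CCC/C(C)=C/CC/C(C)=C/CC/C(C)=C/CO | starting material
2 | [(2R,3R)-3-methyl-3-[(3E,7E)-4,8,12-trimethyltrideca-3,7,11-trien-1-yl]oxiran-2-yl]methanol | CC(C)=CCC/C(C)=C/CC/C(C)=C/CC[C@@]1(C)O[C@@H]1CO | intermediate
3 | (2R,3S,6E,10E)-3-hydroperoxy-3,7,11,15-tetramethylhexadeca-6,10,14-triene-1,2-diol | CC(C)=CCC/C(C)=C/CC/C(C)=C/CC[C@@](OO)(C)[C@H](O)CO | intermediate
4 | potassium (2R,3S,6E,10E)-1,2-dihydroxy-3,7,11,15-tetramethylhexadeca-6,10,14-triene-3-peroxolate (potassium peroxide) | CC(C)=CCC/C(C)=C/CC/C(C)=C/CC[C@@](O[O-])(C)[C@H](O)CO.[K+] | intermediate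
5 | (2R,3S,6E,10E)-3,7,11,15-tetramethyl-3-[(triethylsilyl)peroxy]hexadeca-6,10,14-triene-1,2-diol | CC(C)=CCC/C(C)=C/CC/C(C)=C/CC[C@@](OO[Si](CC)(CC)CC)(C)[C@H](O)CO | intermediate
6 | (2S,5E,9E)-2,6,10,14-tetramethyl-2-[(triethylsilyl)peroxy]pentadeca-5,9,13-trienal | CC(C)=CCC/C(C)=C/CC/C(C)=C/CC[C@@](OO[Si](CC)(CC)CC)(C)C=O | intermediate
7 | (triphenylphosphoranylidene)acetaldehyde | O=CC=P(c1ccccc1)(c1ccccc1)c1ccccc1 | starting material
8 | (2E,4S,7E,11E)-4,8,12,16-tetramethyl-4-[(triethylsilyl)peroxy]heptadeca-2,7,11,15-tetraenal | CC(C)=CCC/C(C)=C/CC/C(C)=C/CC[C@@](OO[Si](CC)(CC)CC)(C)/C=C/C=O | intermediate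
9 | (4S,7E,11E)-4,8,12,16-tetramethyl-4-[(triethylsilyl)peroxy]heptadeca-7,11,15-trienal | CC(C)=CCC/C(C)=C/CC/C(C)=C/CC[C@@](OO[Si](CC)(CC)CC)(C)CCC=O | intermediate
10 | propanoyl chloride | CCC(=O)Cl | starting material
11 | methylketene (prop-1-en-1-one) | CC=C=O | intermediate
12 | (3S,4R)-3-methyl-4-[(3S,6E,10E)-3,7,11,15-tetramethyl-3-[(triethylsilyl)peroxy]hexadeca-6,10,14-trien-1-yl]oxetan-2-one | CC(C)=CCC/C(C)=C/CC/C(C)=C/CC[C@@](OO[Si](CC)(CC)CC)(C)CC[C@H]1OC(=O)[C@H]1C | intermediate
13 | caesium (3S,6E,10E)-3,7,11,15-tetramethyl-1-[(2R,3S)-3-methyl-4-oxooxetan-2-yl]hexadeca-6,10,14-triene-3-peroxolate (caesium peroxide) | CC(C)=CCC/C(C)=C/CC/C(C)=C/CC[C@@](O[O-])(C)CC[C@H]1OC(=O)[C@H]1C.[Cs+] | intermediate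
14 | caesium (2S)-2-[(3S,6S)-6-methyl-6-[(3E,7E)-4,8,12-trimethyltrideca-3,7,11-trien-1-yl]-1,2-dioxan-3-yl]propanoate (caesium carboxylate) | CC(C)=CCC/C(C)=C/CC/C(C)=C/CC[C@@]1(C)CC[C@@H]([C@H](C)C(=O)[O-])OO1.[Cs+] | intermediate
15 | (2S)-2-[(3S,6S)-6-methyl-6-[(3E,7E)-4,8,12-trimethyltrideca-3,7,11-trien-1-yl]-1,2-dioxan-3-yl]propanoic acid | CC(C)=CCC/C(C)=C/CC/C(C)=C/CC[C@@]1(C)CC[C@@H]([C@H](C)C(=O)O)OO1 | target

**Step count and risks**

Total step count: 8. Longest linear sequence: 8 steps (1 to 15).

Steps most likely to fail: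

Step 8 (proposed new method). Fluoride or the peroxide anion may attack the lactone carbonyl, or base may cleave the O–O bond next to the C3–H of the product faster than the ring closes. The fallback uses known chemistry, sets out from 9 and comes back at 15. Wittig olefination of 9 with methyl 2-(triphenylphosphoranylidene)propanoate (toluene, 60 °C) would give the enoate methyl (2E,6S,9E,13E)-2,6,10,14,18-pentamethyl-6-[(triethylsilyl)peroxy]nonadeca-2,9,13,17-tetraenoate F1. Desilylation with HF·pyridine in THF would give the free hydroperoxide methyl (2E,6S,9E,13E)-6-hydroperoxy-2,6,10,14,18-pentamethylnonadeca-2,9,13,17-tetraenoate F2. Amine-promoted intramolecular peroxide conjugate addition (Et2NH, CF3CH2OH, rt; 6-exo-trig) would give methyl (2S)-2-[(3S,6S)-6-methyl-6-[(3E,7E)-4,8,12-trimethyltrideca-3,7,11-trien-1-yl]-1,2-dioxan-3-yl]propanoate F3, and LiOH in THF/H2O at 0 °C would hydrolyse it to 15. This path gives up catalyst control of C3 and Cα, so F3 would have to be separated from its C3/Cα isomers by chromatography.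

Step 3. The primary hydroxyl may be silylated, or the β-hydroxy peroxide anion may fragment, in competition with O-silylation of the peroxide. The fallback sets out from 2 and comes back at 5. The primary alcohol is masked first (NaH, 4-methoxybenzyl chloride, Bu4NI, THF, 0 °C) as (2R,3R)-2-{[(4-methoxyphenyl)methoxy]methyl}-3-methyl-3-[(3E,7E)-4,8,12-trimethyltrideca-3,7,11-trien-1-yl]oxirane F4. Perhydrolysis as in step 2 would give (2R,3S,6E,10E)-3-hydroperoxy-1-[(4-methoxyphenyl)methoxy]-3,7,11,15-tetramethylhexadeca-6,10,14-trien-2-ol F5, in which only a hindered secondary hydroxyl competes. Silylation (Et3SiCl, imidazole, CH2Cl2, −20 °C) would give (2R,3S,6E,10E)-1-[(4-methoxyphenyl)methoxy]-3,7,11,15-tetramethyl-3-[(triethylsilyl)peroxy]hexadeca-6,10,14-trien-2-ol F6, and oxidative removal of the benzyl ether (2,3-dichloro-5,6-dicyano-1,4-benzoquinone, CH2Cl2/pH 7 buffer, 0 °C) would return 5.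

Step 5. The stabilised ylide may add slowly to the neopentyl-type aldehyde, so that thermal loss of the silyl peroxide or a second homologation of the enal competes. The fallback sets out from 6, comes back at 9 and does not pass through enal 8. Horner–Wadsworth–Emmons olefination with the more nucleophilic triethyl phosphonoacetate (LiCl, iPr2NEt, MeCN, 0 °C) would give ethyl (2E,4S,7E,11E)-4,8,12,16-tetramethyl-4-[(triethylsilyl)peroxy]heptadeca-2,7,11,15-tetraenoate F7. Concerted diimide reduction of the only disubstituted, conjugated alkene (2-nitrobenzenesulfonylhydrazide, Et3N, CH2Cl2, rt) would give ethyl (4S,7E,11E)-4,8,12,16-tetramethyl-4-[(triethylsilyl)peroxy]heptadeca-7,11,15-trienoate F8, and partial reduction with iBu2AlH (toluene, −78 °C) would give 9.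

**Further compounds**

F1 | step 8 | methyl (2E,6S,9E,13E)-2,6,10,14,18-pentamethyl-6-[(triethylsilyl)peroxy]nonadeca-2,9,13,17-tetraenoate | CC(C)=CCC/C(C)=C/CC/C(C)=C/CC[C@@](OO[Si](CC)(CC)CC)(C)CC/C=C(\C)C(=O)OC
F2 | step 8 | methyl (2E,6S,9E,13E)-6-hydroperoxy-2,6,10,14,18-pentamethylnonadeca-2,9,13,17-tetraenoate | CC(C)=CCC/C(C)=C/CC/C(C)=C/CC[C@@](OO)(C)CC/C=C(\C)C(=O)OC
F3 | step 8 | methyl (2S)-2-[(3S,6S)-6-methyl-6-[(3E,7E)-4,8,12-trimethyltrideca-3,7,11-trien-1-yl]-1,2-dioxan-3-yl]propanoate | CC(C)=CCC/C(C)=C/CC/C(C)=C/CC[C@@]1(C)CC[C@@H]([C@H](C)C(=O)OC)OO1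
F4 | step 3 | (2R,3R)-2-{[(4-methoxyphenyl)methoxy]methyl}-3-methyl-3-[(3E,7E)-4,8,12-trimethyltrideca-3,7,11-trien-1-yl]oxirane | CC(C)=CCC/C(C)=C/CC/C(C)=C/CC[C@@]1(C)O[C@@H]1COCc1ccc(OC)cc1
F5 | step 3 | (2R,3S,6E,10E)-3-hydroperoxy-1-[(4-methoxyphenyl)methoxy]-3,7,11,15-tetramethylhexadeca-6,10,14-trien-2-ol | CC(C)=CCC/C(C)=C/CC/C(C)=C/CC[C@@](OO)(C)[C@H](O)COCc1ccc(OC)cc1
F6 | step 3 | (2R,3S,6E,10E)-1-[(4-methoxyphenyl)methoxy]-3,7,11,15-tetramethyl-3-[(triethylsilyl)peroxy]hexadeca-6,10,14-trien-2-ol | CC(C)=CCC/C(C)=C/CC/C(C)=C/CC[C@@](OO[Si](CC)(CC)CC)(C)[C@H](O)COCc1ccc(OC)cc1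
F7 | step 5 | ethyl (2E,4S,7E,11E)-4,8,12,16-tetramethyl-4-[(triethylsilyl)peroxy]heptadeca-2,7,11,15-tetraenoate | CC(C)=CCC/C(C)=C/CC/C(C)=C/CC[C@@](OO[Si](CC)(CC)CC)(C)/C=C/C(=O)OCC
F8 | step 5 | ethyl (4S,7E,11E)-4,8,12,16-tetramethyl-4-[(triethylsilyl)peroxy]heptadeca-7,11,15-trienoate | CC(C)=CCC/C(C)=C/CC/C(C)=C/CC[C@@](OO[Si](CC)(CC)CC)(C)CCC(=O)OCC
A1 | direct plan | (2R,3S,6E,10E)-3-hydroperoxy-3,7,11,15-tetramethylhexadeca-6,10,14-triene-1,2-diol | CC(C)=CCC/C(C)=C/CC/C(C)=C/CC[C@@](OO)(C)[C@H](O)CO
A2 | direct plan | (3S,4R)-5-[(tert-butyldimethylsilyl)oxy]-4-methylpent-1-yn-3-yl methanesulfonate | C#C[C@@H](OS(C)(=O)=O)[C@H](C)CO[Si](C)(C)C(C)(C)C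
A3 | direct plan | tert-butyldimethyl{[(2R,3S)-2-methyl-3-{[(3S,6E,10E)-3,7,11,15-tetramethylhexadeca-1,6,10,14-tetraen-3-yl]peroxy}pent-4-en-1-yl]oxy}silane | CC(C)=CCC/C(C)=C/CC/C(C)=C/CC[C@@](OO[C@@H](C=C)[C@H](C)CO[Si](C)(C)C(C)(C)C)(C)C=C
A4 | direct plan | tert-butyldimethyl{(2R)-2-[(3S,6S)-6-methyl-6-[(3E,7E)-4,8,12-trimethyltrideca-3,7,11-trien-1-yl]-3,6-dihydro-1,2-dioxin-3-yl]propoxy}silane | CC(C)=CCC/C(C)=C/CC/C(C)=C/CC[C@@]1(C)C=C[C@@H]([C@H](C)CO[Si](C)(C)C(C)(C)C)OO1
A5 | direct plan | (2R)-2-[(3S,6S)-6-methyl-6-[(3E,7E)-4,8,12-trimethyltrideca-3,7,11-trien-1-yl]-1,2-dioxan-3-yl]propan-1-ol | CC(C)=CCC/C(C)=C/CC/C(C)=C/CC[C@@]1(C)CC[C@@H]([C@H](C)CO)OO1
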